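## Structural features

The target is a flavone: a benzo ring A fused to a 4-pyranone ring C, which carries an unsubstituted phenyl ring B at C2. Ring A bears hydroxyl groups at C5 and C7 and, between them at C6, a 1-methylpiperidin-2-yl ring joined through the C6–C2' bond; C8 carries only hydrogen. The single stereocentre is C2' (R; N > C6 > C3' > H), benzylic and alpha to nitrogen, with no neighbouring stereocentre, so the stereochemical problem is one absolute configuration next to an aryl group substituted at both ortho positions. The fragile elements are three. The phenolic Mannich-base array (free C5 and C7 hydroxyls flanking a benzylic amine) can ionise at C2'–N through a quinone methide and racemise. The pyranone ring is opened by strong base or nucleophiles at C2 and is reducible at C2=C3. The 5-hydroxyflavone motif can, under hot strong acid, reclose on the other phenol and move the C6 substituent to C8. The real difficulty is therefore to place the heterocycle at C6 and not at C8, and to set C2' without harsh deprotections afterwards. The key step exploits the fact that the oxygenated carbons C5 and C7 are exactly the two ortho positions of the carbon that holds the nitrogen ring: as a 2-pyridyl group at C6, that ring can direct palladium to C5–H and C7–H and to no other position.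

## Logic of the disconnections

**10 ⇒ 9.** The two O–acyl bonds on the C5 and C7 oxygens are cut, so both phenols are masked as esters. The free bisphenol beside the benzylic amine is the one form in which C2' can ionise, so it should exist only at the end. The acyl groups are those the C–H oxygenation installs, so no protecting-group step is added. The gain is a neutral amine that can be purified and assayed for enantiopurity. The demand is a cleavage that is cold, brief and free of strong acid or base, so that C2' and ring C are untouched.

**9 ⇒ 7 (8 is the salt first formed).** No skeletal bond is cut; the six C–H bonds on C2' to C6' and the C2' stereocentre are removed, so the saturated ring becomes an aromatic N-methylpyridinium ring. Only an sp2 nitrogen ring can serve the earlier C–H oxygenation, and a pyridinium is the activated form that undergoes enantioselective hydrogenation. The gain is a flat precursor without stereocentres. The demand is heavy: the cationic ring must be reduced while C2=C3 and C4=O are spared, and the faces at C2' must be told apart next to a doubly ortho-substituted aryl group.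

**7 ⇒ 6.** The N–CH3 bond is cut. The methyl group is needed in the target and also activates the ring for reduction. It must come after the oxygenation, because a quaternised nitrogen cannot bind palladium. The gain is a neutral pyridine. The demand is alkylation at nitrogen only, beside a twisted and crowded aryl group, without touching the C4 carbonyl oxygen or the esters.

**6 ⇒ 3 + 4 (5 is the mono-oxygenated stage).** The C5–O and C7–O bonds are cut. One directing group accounts for both oxygens and for the absence of oxygen at C8. The gain is large: ring A loses all heteroatom substituents, and the 6-versus-8 question reduces to choosing a 6-substituted starting material. The demand is that the directed oxygenation runs twice, the second time peri to the C4 carbonyl and beside the first ester.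

**3 ⇒ 1 + 2.** The C6–C2' biaryl bond is cut. It is an sp2–sp2 bond between two commercial partners. The demand is a 2-pyridyl nucleophile that transfers cleanly and does not add to the enone, which points to zinc and not boron.

## Other disconnections considered

**Alternative 1:** The piperidine is cut at C5'–C6' and C6'–N, so that C6' comes from carbon monoxide.
- **Forward step:** the homoallylic amine (R)-1-[4-(benzyloxy)-2,6-dimethoxyphenyl]-N-methylbut-3-en-1-amine A1 would be hydroformylated at its terminal carbon with Rh(acac)(CO)2, a wide-bite-angle bisphosphite, CO and H2. The linear aldehyde condenses with the secondary amine and the cyclic iminium or enamine is hydrogenated by the same rhodium hydride, giving (R)-2-[4-(benzyloxy)-2,6-dimethoxyphenyl]-1-methylpiperidine A2.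
- **In favour:** C2' is set before ring closure, for instance by auxiliary-controlled allylation (sulfinimine chemistry) starting from 4-(benzyloxy)-2,6-dimethoxybenzaldehyde A3, and the ring closure does not touch it. The aryl ring of A2 is symmetric, so later acylation ortho to the freed phenol can only lead to the 6-substituted pattern.
- **Against:** A2 contains none of ring C. Debenzylation, C-acylation, diketone or chalcone formation, pyranone closure and a twofold O-demethylation still follow, about a dozen steps in all against five. The demethylation exposes a 5-hydroxyflavone and an electron-rich benzylic amine to strong acid, the conditions that invite 6-to-8 isomerisation and ionisation at C2'.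
- **Comparison:** on control of C2' this alternative is the better plan, since it uses an auxiliary and not the hydrogenation of a hindered pyridinium, and the chromone alkene never meets hydrogen. On regiochemistry the two are equal. On step economy and mildness of the end game the chosen plan is ahead. Mechanistically, the linear-versus-branched question of the hydroformylation replaces the once-versus-twice question of the acetoxylation.

**Alternative 2:** Ring A is removed by cutting C5–C6, C7–C8 and C4a–C5.
- **Forward step:** irradiation of 2-(2-diazoacetyl)-6-phenyl-4H-pyran-4-one A4 would trigger a Wolff rearrangement to a ketene. This would add [2+2] to the siloxyalkyne tert-butyl (R)-2-{[tri(propan-2-yl)silyl]oxyethynyl}piperidine-1-carboxylate A5. The cyclobutenone would open (4π), the dienylketene would close onto the pyranone carbon next to the carbonyl (6π), and tautomerisation would give tert-butyl (R)-2-[5-hydroxy-4-oxo-2-phenyl-7-(triisopropylsilyloxy)-4H-chromen-6-yl]piperidine-1-carboxylate A6.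
- **In favour:** the route is convergent and the mechanism fixes all four ring-A positions (OH at C5, piperidine at C6, silyloxy at C7, H at C8), with the two oxygens differentiated. The stereocentre comes from (R)-1-(tert-butoxycarbonyl)piperidine-2-carboxylic acid A7, without any asymmetric step.
- **Against:** the benzannulation would have to use the C=C bond of an electron-poor 4-pyranone as its vinyl component, which is not an established case. A5 must be made from A7 by homologation to an ynolate and silylation without epimerising the alpha-amino centre. The branched substituent on the alkyne slows the cycloaddition. Desilylation, carbamate removal and N-methylation follow, giving about ten steps in two branches.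
- **Comparison:** it is equal on regiochemistry. It is better on the origin of chirality and in avoiding any hydrogenation near the chromone. It is worse on precedent for the key step, since the chosen acetoxylation rests on a broad class of 2-arylpyridines, and worse on step count.

**Alternative 3:** Ring C is cut at C4a–C4, C4–C3 and O1–C2.
- **Forward step:** 2-iodo-3,5-dimethoxy-4-[(R)-1-methylpiperidin-2-yl]phenol A8, carbon monoxide and phenylacetylene A9 would be joined by PdCl2(PPh3)2 in diethylamine. Zerovalent palladium inserts into C–I, CO insertion gives an aroyl palladium, coupling with the alkyne gives an ynone, and amine-mediated 6-endo closure of the phenol gives 5,7-dimethoxy-6-[(R)-1-methylpiperidin-2-yl]flavone A10.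
- **In favour:** ring C and ring B are added in one well-established operation. The phenol before iodination is symmetric, so the 6-pattern is guaranteed. The chromone alkene is formed after the stereocentre.
- **Against:** the stereochemical problem is only moved, since enantiopure A8 still needs its own asymmetric synthesis of a doubly ortho-substituted 2-arylpiperidine. The 5-exo closure to an aurone can compete. A10 is a bis(methyl ether), and cleaving the C7 ether needs BBr3 or hot acid, with the same risks to C2' and to the 6-position as in Alternative 1. About nine steps would be needed.
- **Comparison:** it is equal on regiochemistry. It is better on the reliability of the ring-forming step, since the chosen key step must succeed twice, the second time at a peri position. It is worse on step count and end game, and it gives no answer for C2'.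

Key step: step 2

Remark on the chemistry: the structures of the key-step substrate 3 and product 6 were checked atom by atom against the target numbering and need no correction; C2' of the target is (R); the ligand antipode in step 4 is the one that proves to give (R) on this substrate, and both antipodes are commercially available.

## Route

Step 1
Reactants: 1 6-bromoflavone (6-bromo-2-phenyl-4H-chromen-4-one); 2 2-pyridylzinc bromide (0.5 M in THF, 1.5 equiv)
Product: 3 2-phenyl-6-(pyridin-2-yl)-4H-chromen-4-one
Conditions: Pd(PPh3)4 (5 mol %), THF, 65 °C
Reagents that add atoms: none
Why: Negishi coupling: zerovalent palladium inserts into the C6–Br bond, the 2-pyridyl group is transferred from zinc and reductive elimination forms the C6–C2' bond; 2-pyridylzinc halides, unlike 2-pyridylboron reagents, do not protodemetalate quickly, and organozinc halides do not add to the pyranone carbonyl or its enone.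

Step 2
Reactants: 3 2-phenyl-6-(pyridin-2-yl)-4H-chromen-4-one; 4 (diacetoxyiodo)benzene (3 equiv, added in portions)
Product: 6 4-oxo-2-phenyl-6-(pyridin-2-yl)-4H-chromene-5,7-diyl diacetate, via 7-acetoxy-6-(pyridin-2-yl)flavone 5 (not isolated)
Conditions: Pd(OAc)2 (10 mol %), AcOH/Ac2O (1:1), 100 °C
Reagents that add atoms: none
Why: The pyridine nitrogen of 3 binds Pd(OAc)2 and an acetate ligand removes the ortho hydrogen by concerted metalation–deprotonation, giving a five-membered palladacycle (Pd, N, pyridine C2, C6, C7); 4 oxidises this divalent palladium aryl to a tetravalent palladium acetate, from which C–O reductive elimination releases the aryl acetate and returns divalent palladium. The closest known reaction type is the Pd(OAc)2-catalysed, pyridine-directed ortho C–H acetoxylation of 2-arylpyridines with PhI(OAc)2, which is known to occur twice on one ring when the oxidant is in excess. The less crowded C7–H should react first to give 5; rotation about the C6–pyridine bond then presents C5–H, where the C4 carbonyl oxygen can take a further coordination site, so that palladium is held in an N,C,O arrangement that compensates for the peri crowding. No ring is closed and no stereocentre is formed. The selectivity needed is positional, C5 and C7 over C8, C3 and ring B, and geometry secures it, since only C5 and C7 can join the pyridine nitrogen in a five-membered palladacycle. Ac2O as co-solvent keeps both phenols acetylated, so that no 2-(2-hydroxyaryl)pyridine chelate forms to sequester the catalyst, and portionwise addition of 4 sustains the slower second cycle.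

Step 3
Reactants: 6 4-oxo-2-phenyl-6-(pyridin-2-yl)-4H-chromene-5,7-diyl diacetate
Product: 7 2-(5,7-diacetoxy-4-oxo-2-phenyl-4H-chromen-6-yl)-1-methylpyridin-1-ium trifluoromethanesulfonate
Conditions: MeOTf (1.1 equiv), CH2Cl2, 0 °C to rt
Reagents that add atoms: methyl trifluoromethanesulfonate, COS(=O)(=O)C(F)(F)F
Why: Menshutkin N-alkylation: the pyridine nitrogen is by far the most nucleophilic site, and the small, hard electrophile reaches it although the aryl group is twisted and substituted at both ortho positions; one equivalent at low temperature should leave the weakly basic C4 carbonyl oxygen and the esters alone. The methyl group is both the activating group for the reduction and the N-substituent of the target.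

Step 4
Reactants: 7 2-(5,7-diacetoxy-4-oxo-2-phenyl-4H-chromen-6-yl)-1-methylpyridin-1-ium trifluoromethanesulfonate
Product: 9 (R)-6-(1-methylpiperidin-2-yl)-4-oxo-2-phenyl-4H-chromene-5,7-diyl diacetate, via (R)-diacetoxy piperidinium triflate 8 (not isolated)
Conditions: [Ir(cod)Cl]2 (2 mol %), SegPhos (4.4 mol %, antipode giving the (R)-amine), nBu4NBr (1 equiv), H2 (40 bar), PhMe/CH2Cl2 (1:1), 30 °C; then aq NaHCO3
Reagents that add atoms: none
Why: Iridium-catalysed asymmetric hydrogenation of an N-alkyl-2-arylpyridinium salt: the iridium hydride formed from [Ir(cod)Cl]2, the bisphosphine, halide and H2 reduces the activated ring by successive hydride transfers and protonations, and the last hydride transfer, to the iminium carbon C2', sets the (R) centre under control of the chiral bisphosphine. The cross-conjugated C2=C3 bond of the pyranone and the aryl esters are not activated by this ionic pathway, the bromide additive supplies the halide with which this catalyst family is established, and the tertiary amine formed cannot capture an acetyl group.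

Step 5
Reactants: 9 (R)-6-(1-methylpiperidin-2-yl)-4-oxo-2-phenyl-4H-chromene-5,7-diyl diacetate
Product: 10 (R)-5,7-dihydroxy-6-(1-methylpiperidin-2-yl)-2-phenyl-4H-chromen-4-one
Conditions: NH3 (7 M in MeOH), 0 °C
Reagents that add atoms: none
Why: Ammonolysis of aryl acetates: both esters have good phenoxide leaving groups (C7–O para and C5–O ortho to the acyl-bearing C4a), so cold methanolic ammonia should suffice. The reagent is volatile, no strong acid or base and no heating is involved, and so C2' and ring C should stay intact.

## Compound list

1 | 6-bromoflavone (6-bromo-2-phenyl-4H-chromen-4-one) | O=c1cc(-c2ccccc2)oc2ccc(Br)cc12 | starting material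
2 | 2-pyridylzinc bromide | Br[Zn]c1ccccn1 | starting material
3 | 2-phenyl-6-(pyridin-2-yl)-4H-chromen-4-one | O=c1cc(-c2ccccc2)oc2ccc(-c3ccccn3)cc12 | intermediate
4 | (diacetoxyiodo)benzene | CC(=O)OI(OC(C)=O)c1ccccc1 | starting material
5 | 4-oxo-2-phenyl-6-(pyridin-2-yl)-4H-chromen-7-yl acetate (7-acetoxy-6-(pyridin-2-yl)flavone) | CC(=O)Oc1cc2oc(-c3ccccc3)cc(=O)c2cc1-c1ccccn1 | intermediate
6 | 4-oxo-2-phenyl-6-(pyridin-2-yl)-4H-chromene-5,7-diyl diacetate | CC(=O)Oc1cc2oc(-c3ccccc3)cc(=O)c2c(OC(C)=O)c1-c1ccccn1 | intermediate
7 | 2-(5,7-diacetoxy-4-oxo-2-phenyl-4H-chromen-6-yl)-1-methylpyridin-1-ium trifluoromethanesulfonate | C[n+]1ccccc1-c1c(OC(C)=O)cc2oc(-c3ccccc3)cc(=O)c2c1OC(C)=O.[O-]S(=O)(=O)C(F)(F)F | intermediate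
8 | (R)-2-(5,7-diacetoxy-4-oxo-2-phenyl-4H-chromen-6-yl)-1-methylpiperidin-1-ium trifluoromethanesulfonate | C[NH+]1CCCC[C@@H]1c1c(OC(C)=O)cc2oc(-c3ccccc3)cc(=O)c2c1OC(C)=O.[O-]S(=O)(=O)C(F)(F)F | intermediate
9 | (R)-6-(1-methylpiperidin-2-yl)-4-oxo-2-phenyl-4H-chromene-5,7-diyl diacetate | CN1CCCC[C@@H]1c1c(OC(C)=O)cc2oc(-c3ccccc3)cc(=O)c2c1OC(C)=O | intermediate
10 | (R)-5,7-dihydroxy-6-(1-methylpiperidin-2-yl)-2-phenyl-4H-chromen-4-one | CN1CCCC[C@@H]1c1c(O)cc2oc(-c3ccccc3)cc(=O)c2c1O | target

## Step count and least certain steps

Total: 5 steps. Longest linear sequence: 5 steps, from 1.

**Step 2 (key step).** The most likely failure is stalling after the first acetoxylation. The second palladation must take place at the position peri to the C4 carbonyl while the new C7 ester twists the pyridine out of the plane of ring A; partial loss of acetyl groups would also tie up palladium as a phenoxide chelate. The fallback sets out from 3 and makes the two C–O bonds under two different directing groups: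
- With about one equivalent of 4 under the same catalyst, the reaction is stopped at 5, which is isolated.
- In CF3CO2H/(CF3CO)2O the pyridine is protonated and the C4 ketone takes over as directing group. [RuCl2(p-cymene)]2 with PhI(OCOCF3)2, a known way to hydroxylate C5 of flavones, should give 5-hydroxy-4-oxo-2-phenyl-6-(pyridin-2-yl)-4H-chromen-7-yl acetate F1 after aqueous work-up.
- Acetylation with Ac2O and pyridine returns to the route at 6; any acetyl lost at C7 is restored in the same operation.

**Step 4.** The risks are incomplete reduction, because the twisted and doubly ortho-substituted aryl group shields C2'; poor facial selectivity in the last hydride transfer, for the same reason; and competing reduction of C2=C3 of the pyranone. The fallback sets out from 7 and gives up asymmetric catalysis for a resolution: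
- Hydrogenation over PtO2 in AcOH (H2, 3 bar, rt, interrupted after three equivalents are taken up) and neutralisation with NaHCO3 should give racemic 6-(1-methylpiperidin-2-yl)-4-oxo-2-phenyl-4H-chromene-5,7-diyl diacetate F2.
- Preparative chromatography on a chiral stationary phase separates the enantiomers. The (R)-enantiomer is 9, where the route is rejoined; (S)-6-(1-methylpiperidin-2-yl)-4-oxo-2-phenyl-4H-chromene-5,7-diyl diacetate F3 is set aside.

**Step 5.** The risks are erosion of enantiopurity by reversible heterolysis of the benzylic C2'–N bond once both flanking phenols are free and partly ionised, and attack of ammonia at C2 of the pyranone with ring opening. The fallback sets out from 7 and reverses the order of the last two operations, so that the stereocentre is formed last and never meets a base: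
- Acid-catalysed methanolysis (TfOH cat., MeOH, 40 °C) should give 2-(5,7-dihydroxy-4-oxo-2-phenyl-4H-chromen-6-yl)-1-methylpyridin-1-ium trifluoromethanesulfonate F4.
- Hydrogenation of F4 with the catalyst of step 4 (ligand of the required handedness) would deliver the salt of 10 directly; brief neutralisation with NaHCO3 rejoins the route at 10.

**Step 1.** The risk is incomplete coupling through decay of the organozinc reagent (protonolysis by adventitious moisture, or homocoupling to a bipyridine that binds palladium). The fallback sets out from 1 and reverses the polarity of the coupling:
- Borylation with B2pin2, Pd(dppf)Cl2 and KOAc in dioxane at 90 °C should give 2-phenyl-6-(4,4,5,5-tetramethyl-1,3,2-dioxaborolan-2-yl)-4H-chromen-4-one F5.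
- Suzuki–Miyaura coupling of F5 with 2-bromopyridine (Pd(PPh3)4, K2CO3, dioxane/water) returns to the route at 3.

## Further compounds

F1 | step 2 | 5-hydroxy-4-oxo-2-phenyl-6-(pyridin-2-yl)-4H-chromen-7-yl acetate | CC(=O)Oc1cc2oc(-c3ccccc3)cc(=O)c2c(O)c1-c1ccccn1
F2 | step 4 | racemic 6-(1-methylpiperidin-2-yl)-4-oxo-2-phenyl-4H-chromene-5,7-diyl diacetate | CN1CCCCC1c1c(OC(C)=O)cc2oc(-c3ccccc3)cc(=O)c2c1OC(C)=O
F3 | step 4 | (S)-6-(1-methylpiperidin-2-yl)-4-oxo-2-phenyl-4H-chromene-5,7-diyl diacetate | CN1CCCC[C@H]1c1c(OC(C)=O)cc2oc(-c3ccccc3)cc(=O)c2c1OC(C)=O
F4 | step 5 | 2-(5,7-dihydroxy-4-oxo-2-phenyl-4H-chromen-6-yl)-1-methylpyridin-1-ium trifluoromethanesulfonate | C[n+]1ccccc1-c1c(O)cc2oc(-c3ccccc3)cc(=O)c2c1O.[O-]S(=O)(=O)C(F)(F)F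
F5 | step 1 | 2-phenyl-6-(4,4,5,5-tetramethyl-1,3,2-dioxaborolan-2-yl)-4H-chromen-4-one | CC1(C)OB(c2ccc3oc(-c4ccccc4)cc(=O)c3c2)OC1(C)C
A1 | alternative 1 | (R)-1-[4-(benzyloxy)-2,6-dimethoxyphenyl]-N-methylbut-3-en-1-amine | CN[C@H](CC=C)c1c(OC)cc(OCc2ccccc2)cc1OC
A2 | alternative 1 | (R)-2-[4-(benzyloxy)-2,6-dimethoxyphenyl]-1-methylpiperidine | CN1CCCC[C@@H]1c1c(OC)cc(OCc2ccccc2)cc1OC
A3 | alternative 1 | 4-(benzyloxy)-2,6-dimethoxybenzaldehyde | O=Cc1c(OC)cc(OCc2ccccc2)cc1OC
A4 | alternative 2 | 2-(2-diazoacetyl)-6-phenyl-4H-pyran-4-one | [N-]=[N+]=CC(=O)c1cc(=O)cc(-c2ccccc2)o1
A5 | alternative 2 | tert-butyl (R)-2-{[tri(propan-2-yl)silyl]oxyethynyl}piperidine-1-carboxylate | CC(C)(C)OC(=O)N1CCCC[C@@H]1C#CO[Si](C(C)C)(C(C)C)C(C)C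
A6 | alternative 2 | tert-butyl (R)-2-[5-hydroxy-4-oxo-2-phenyl-7-(triisopropylsilyloxy)-4H-chromen-6-yl]piperidine-1-carboxylate | CC(C)(C)OC(=O)N1CCCC[C@@H]1c1c(O[Si](C(C)C)(C(C)C)C(C)C)cc2oc(-c3ccccc3)cc(=O)c2c1O
A7 | alternative 2 | (R)-1-(tert-butoxycarbonyl)piperidine-2-carboxylic acid | CC(C)(C)OC(=O)N1CCCC[C@@H]1C(=O)O
A8 | alternative 3 | 2-iodo-3,5-dimethoxy-4-[(R)-1-methylpiperidin-2-yl]phenol | CN1CCCC[C@@H]1c1c(OC)cc(O)c(I)c1OC
A9 | alternative 3 | phenylacetylene | C#Cc1ccccc1
A10 | alternative 3 | 5,7-dimethoxy-6-[(R)-1-methylpiperidin-2-yl]flavone | CN1CCCC[C@@H]1c1c(OC)cc2oc(-c3ccccc3)cc(=O)c2c1OC
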